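The piperidine carries no substituent on C3'–C6', so its ring is disconnected at C4'–C5', far from the C2' stereocentre that joins it to C6 of flavone ring A. One ring-closing metathesis joins an allyl group on N1' to an allyl group on C2' and closes the six-membered nitrogen ring without touching that stereocentre, which is set beforehand by sulfinamide-directed allylation of a benzaldimine. The precursor is the methyl carbamate of an N-allyl (R)-1-arylbut-3-enylamine whose aryl group is a differentiated phloroglucinol (4-O-benzyl, 2,6-di-O-methyl). The carbamate later becomes N-methyl, and the flavone is built last on the freed 4-OH.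

Key step: step 5

Remark: primed locants denote the piperidine (N1', C2'–C6'); unprimed locants and ring A refer to the flavone. The target's only stereocentre, C2', is (R).
Remark: amine 9 is formed as its hydrochloride and is written as the free base that NaHCO3 releases in the same flask.

Step 1
Reactants: 1 4-hydroxy-2,6-dimethoxybenzaldehyde; 2 benzyl bromide
Product: 3 4-(benzyloxy)-2,6-dimethoxybenzaldehyde
Conditions: K2CO3, DMF, rt to 50 °C
Reagents that add atoms: benzyl bromide (2), BrCc1ccccc1
Why: Williamson ether synthesis: K2CO3 deprotonates the only acidic site, the 4-OH, and the phenoxide displaces bromide from benzyl bromide, while the aldehyde and the methyl ethers are inert.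

Step 2
Reactants: 3 4-(benzyloxy)-2,6-dimethoxybenzaldehyde; 4 (S)-tert-butanesulfinamide; 5 allyl bromide
Product: 7 (S)-N-[(1R)-1-(4-benzyloxy-2,6-dimethoxyphenyl)but-3-en-1-yl]-2-methylpropane-2-sulfinamide, via sulfinyl aldimine 6 (not isolated)
Conditions: Ti(OEt)4, THF, 65 °C; then In powder, allyl bromide, 60 °C
Reagents that add atoms: (S)-tert-butanesulfinamide (4), CC(C)(C)[S@](=O)N; allyl bromide (5), C=CCBr
Why: One-pot tert-butanesulfinamide condensation and indium-mediated Barbier-type allylation (α-aminoallylation of an aldehyde): Ti(OEt)4 drives formation of the E-aldimine, and the allylindium reagent then adds through a chair transition state in which indium is bound to the sulfinyl oxygen and the tert-butyl group lies equatorial, so that the (S)-sulfinyl group delivers allyl to the Re face and should set the carbinamine carbon, the later C2', as (R).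

Step 3
Reactants: 7 (S)-N-[(1R)-1-(4-benzyloxy-2,6-dimethoxyphenyl)but-3-en-1-yl]-2-methylpropane-2-sulfinamide; 8 methyl chloroformate
Product: 10 methyl N-[(1R)-1-(4-benzyloxy-2,6-dimethoxyphenyl)but-3-en-1-yl]carbamate, via primary amine 9 (not isolated)
Conditions: HCl (4 M in dioxane), MeOH, 0 °C; concentrate; then ClCO2Me, NaHCO3, CH2Cl2/H2O, 0 °C to rt
Reagents that add atoms: methyl chloroformate (8), COC(=O)Cl
Why: Acid methanolysis of the S–N bond (standard removal of the tert-butanesulfinyl auxiliary) followed by Schotten–Baumann N-acylation of the liberated amine; cold, brief, near-stoichiometric acid keeps the electron-rich benzylic C–N bond from ionising, and the stereocentre is not involved.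

Step 4
Reactants: 10 methyl N-[(1R)-1-(4-benzyloxy-2,6-dimethoxyphenyl)but-3-en-1-yl]carbamate; 5 allyl bromide
Product: 11 methyl N-allyl-N-[(1R)-1-(4-benzyloxy-2,6-dimethoxyphenyl)but-3-en-1-yl]carbamate
Conditions: NaH, allyl bromide, DMF, 0 °C to rt
Reagents that add atoms: allyl bromide (5), C=CCBr
Why: N-Alkylation of a carbamate: NaH removes the only acidic proton (N–H) and the anion displaces bromide from allyl bromide in an SN2 reaction, leaving the stereocentre untouched.

Step 5
Reactants: 11 methyl N-allyl-N-[(1R)-1-(4-benzyloxy-2,6-dimethoxyphenyl)but-3-en-1-yl]carbamate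
Product: 12 methyl (2R)-2-(4-benzyloxy-2,6-dimethoxyphenyl)-3,6-dihydro-2H-pyridine-1-carboxylate
Conditions: second-generation Grubbs catalyst RuCl2(=CHPh)(PCy3)(H2IMes) (3 mol%; H2IMes = 1,3-dimesitylimidazolidin-2-ylidene), CH2Cl2 (0.01 M), 40 °C
Reagents that add atoms: none
Why: Ring-closing olefin metathesis: the ruthenium benzylidene exchanges onto the less hindered N-allyl terminus, the resulting alkylidene adds across the alkene of the C2'-allyl group to give a ruthenacyclobutane, and cycloreversion releases the C4'=C5' bond and, after turnover, ethylene, whose loss drives the reaction. The closest known reaction type is the ring-closing metathesis of N-acyl N-allyl homoallylic amines to 1,2,3,6-tetrahydropyridines. The one ring formed, the six-membered nitrogen ring, closes by intramolecular alkene–alkylidene [2+2] cycloaddition and cycloreversion between the two internal alkene carbons, so that both CH2= termini leave and C4' and C5' become the ring alkene. No stereocentre is created; C2', set in step 2, has no bond made or broken and lies two atoms from the new alkene. The step needs cyclisation to win over intermolecular metathesis and no migration of the alkene toward C2': high dilution, the strain-free six-membered ring and the carbamate, whose rotamers bring the two allyl groups together and whose non-basic nitrogen cannot bind ruthenium, should secure the former, and a short reaction time at 40 °C the latter.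

Step 6
Reactants: 12 methyl (2R)-2-(4-benzyloxy-2,6-dimethoxyphenyl)-3,6-dihydro-2H-pyridine-1-carboxylate
Product: 13 methyl (2R)-2-(4-hydroxy-2,6-dimethoxyphenyl)piperidine-1-carboxylate
Conditions: H2 (1 atm), 10% Pd/C, MeOH/EtOAc, rt
Reagents that add atoms: none
Why: Heterogeneous catalytic hydrogenation saturates C4'=C5' and hydrogenolyses the aryl benzyl ether in the same operation, whereas the N-acylated benzylic C2'–N bond and the methyl ethers are stable under these neutral conditions.

Step 7
Reactants: 13 methyl (2R)-2-(4-hydroxy-2,6-dimethoxyphenyl)piperidine-1-carboxylate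
Product: 14 3,5-dimethoxy-4-[(2R)-1-methylpiperidin-2-yl]phenol
Conditions: LiAlH4, THF, 0 °C to reflux; aq. potassium sodium tartrate work-up, pH 9
Reagents that add atoms: none
Why: LiAlH4 reduction of a carbamate to an N-methyl amine (via the formamide and iminium stages); the phenol is merely carried as its aluminate and no bond at C2' is made or broken.

Step 8
Reactants: 14 3,5-dimethoxy-4-[(2R)-1-methylpiperidin-2-yl]phenol; 15 acetic anhydride
Product: 16 1-{6-hydroxy-2,4-dimethoxy-3-[(2R)-1-methylpiperidin-2-yl]phenyl}ethan-1-one
Conditions: Ac2O, BF3·OEt2, CH2Cl2, 0 °C to rt; then K2CO3, MeOH/H2O, rt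
Reagents that add atoms: acetic anhydride (15), CC(=O)OC(C)=O
Why: BF3-mediated Friedel–Crafts C-acetylation (with Fries-type transfer of any O-acetyl first formed): the two free ring positions, both ortho to the phenol and para to a methoxy group, are equivalent, the amine is masked as its BF3 adduct, and the product is held as a difluoroboron chelate of the new ortho-hydroxy ketone that the basic methanol work-up opens.

Step 9
Reactants: 16 1-{6-hydroxy-2,4-dimethoxy-3-[(2R)-1-methylpiperidin-2-yl]phenyl}ethan-1-one; 17 methyl benzoate
Product: 19 5,7-dimethoxy-6-[(2R)-1-methylpiperidin-2-yl]-2-phenyl-4H-chromen-4-one, via 1,3-diketone 18 (not isolated)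
Conditions: PhCO2Me, NaH, DMF, 0 °C to rt; then AcOH, conc. HCl, 50 °C
Reagents that add atoms: methyl benzoate (17), COC(=O)c1ccccc1
Why: Crossed Claisen condensation of the phenoxide–enolate dianion of 16 with methyl benzoate gives the 1,3-diketone of a Baker–Venkataraman flavone synthesis, and acid then cyclodehydrates it by attack of the single free phenol oxygen on the benzoyl carbonyl, so that O1 can only be the oxygen para to the piperidine and the flavone must carry the piperidine at C6.

Step 10
Reactants: 19 5,7-dimethoxy-6-[(2R)-1-methylpiperidin-2-yl]-2-phenyl-4H-chromen-4-one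
Product: 20 5,7-dihydroxy-6-[(2R)-1-methylpiperidin-2-yl]-2-phenyl-4H-chromen-4-one
Conditions: BBr3, CH2Cl2, −78 °C to rt; MeOH, then aq. NaHCO3
Reagents that add atoms: none
Why: Lewis-acid cleavage of aryl methyl ethers: BBr3 binds each ether oxygen and bromide removes the methyl group by SN2 (the 5-O-methyl helped by chelation to the C4 carbonyl), while the boron-complexed, electron-poor flavone disfavours ionisation of the protonated or boron-bound C2'–N bond at low temperature.

Compound list
1 | 4-hydroxy-2,6-dimethoxybenzaldehyde | COc1cc(O)cc(OC)c1C=O | starting material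
2 | benzyl bromide | BrCc1ccccc1 | starting material
3 | 4-(benzyloxy)-2,6-dimethoxybenzaldehyde | COc1cc(OCc2ccccc2)cc(OC)c1C=O | intermediate
4 | (S)-tert-butanesulfinamide | CC(C)(C)[S@](=O)N | starting material
5 | allyl bromide | C=CCBr | starting material
6 | (S,E)-N-[(4-benzyloxy-2,6-dimethoxyphenyl)methylidene]-2-methylpropane-2-sulfinamide (not isolated) | CC(C)(C)[S@](=O)/N=C/c1c(OC)cc(OCc2ccccc2)cc1OC | intermediate
7 | (S)-N-[(1R)-1-(4-benzyloxy-2,6-dimethoxyphenyl)but-3-en-1-yl]-2-methylpropane-2-sulfinamide | CC(C)(C)[S@](=O)N[C@H](CC=C)c1c(OC)cc(OCc2ccccc2)cc1OC | intermediate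
8 | methyl chloroformate | COC(=O)Cl | starting material
9 | (1R)-1-(4-benzyloxy-2,6-dimethoxyphenyl)but-3-en-1-amine (not isolated; hydrochloride until NaHCO3 is added) | N[C@H](CC=C)c1c(OC)cc(OCc2ccccc2)cc1OC | intermediate
10 | methyl N-[(1R)-1-(4-benzyloxy-2,6-dimethoxyphenyl)but-3-en-1-yl]carbamate | COC(=O)N[C@H](CC=C)c1c(OC)cc(OCc2ccccc2)cc1OC | intermediate
11 | methyl N-allyl-N-[(1R)-1-(4-benzyloxy-2,6-dimethoxyphenyl)but-3-en-1-yl]carbamate | COC(=O)N(CC=C)[C@H](CC=C)c1c(OC)cc(OCc2ccccc2)cc1OC | intermediate
12 | methyl (2R)-2-(4-benzyloxy-2,6-dimethoxyphenyl)-3,6-dihydro-2H-pyridine-1-carboxylate | COC(=O)N1CC=CC[C@@H]1c1c(OC)cc(OCc2ccccc2)cc1OC | intermediate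
13 | methyl (2R)-2-(4-hydroxy-2,6-dimethoxyphenyl)piperidine-1-carboxylate | COC(=O)N1CCCC[C@@H]1c1c(OC)cc(O)cc1OC | intermediate
14 | 3,5-dimethoxy-4-[(2R)-1-methylpiperidin-2-yl]phenol | CN1CCCC[C@@H]1c1c(OC)cc(O)cc1OC | intermediate
15 | acetic anhydride | CC(=O)OC(C)=O | starting material
16 | 1-{6-hydroxy-2,4-dimethoxy-3-[(2R)-1-methylpiperidin-2-yl]phenyl}ethan-1-one | CN1CCCC[C@@H]1c1c(OC)cc(O)c(C(C)=O)c1OC | intermediate
17 | methyl benzoate | COC(=O)c1ccccc1 | starting material
18 | 1-{6-hydroxy-2,4-dimethoxy-3-[(2R)-1-methylpiperidin-2-yl]phenyl}-3-phenylpropane-1,3-dione (not isolated) | CN1CCCC[C@@H]1c1c(OC)cc(O)c(C(=O)CC(=O)c2ccccc2)c1OC | intermediate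
19 | 5,7-dimethoxy-6-[(2R)-1-methylpiperidin-2-yl]-2-phenyl-4H-chromen-4-one | CN1CCCC[C@@H]1c1c(OC)cc2oc(-c3ccccc3)cc(=O)c2c1OC | intermediate
20 | 5,7-dihydroxy-6-[(2R)-1-methylpiperidin-2-yl]-2-phenyl-4H-chromen-4-one | CN1CCCC[C@@H]1c1c(O)cc2oc(-c3ccccc3)cc(=O)c2c1O | target

Total step count: 10. Longest linear sequence: 10 steps (1 to 20).

Steps most likely to fail

Step 8 (C-acetylation). The Lewis acid may ionise the C2'–N bond of the very electron-rich benzylic amine, which would racemise or open the ring. It may also remove the methyl group from the methoxy oxygen lying between the acetyl group and the piperidine, which would later allow closure of the pyranone to the wrong oxygen. The fallback avoids Lewis acid and uses carbanion chemistry; it sets out from 14 and comes back at 16. The phenol is protected with MOMCl and NaH in THF as the methoxymethyl ether (2R)-2-[2,6-dimethoxy-4-(methoxymethoxy)phenyl]-1-methylpiperidine F1. Directed ortho-lithiation with n-BuLi in THF at 0 °C takes place at the position flanked by the methoxymethoxy and a methoxy group, and quenching with N-methoxy-N-methylacetamide should give the ketone 1-{2,4-dimethoxy-6-(methoxymethoxy)-3-[(2R)-1-methylpiperidin-2-yl]phenyl}ethan-1-one F2. Dilute HCl in MeOH at rt then removes the acetal and delivers 16.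

Step 10 (double O-demethylation). Cleavage may stop at the hindered 7-O-methyl, or prolonged acid exposure may open the C2'–N bond once both flanking phenols are free and erode the enantiomeric purity. The fallback splits the task into two mechanistically different cleavages; it sets out from 19 and comes back at 20. BCl3 in CH2Cl2 at −78 to 0 °C should remove only the chelated 5-O-methyl and give 5-hydroxy-7-methoxy-6-[(2R)-1-methylpiperidin-2-yl]-2-phenyl-4H-chromen-4-one F3. Sodium ethanethiolate NaSEt in DMF at about 100 °C then removes the 7-O-methyl by SN2 attack at the methyl carbon under basic conditions; the 7-oxygen is para to the C4 carbonyl and a good leaving group, and no acid is present to ionise C2'–N.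

Step 2 (one-pot aminoallylation). The two ortho-methoxy groups may compete for the metal and loosen the chair transition state, giving poor facial selectivity. Slow condensation of the hindered aldehyde may also leave aldehyde that is allylated to the alcohol. The fallback replaces auxiliary control by reagent control; it sets out from 3 and comes back at 9. LiN(SiMe3)2 in THF converts 3 into the N-silyl imine (E)-1-(4-benzyloxy-2,6-dimethoxyphenyl)-N-(trimethylsilyl)methanimine F4. Allylboration with B-allyldiisopinocampheylborane prepared from (−)-α-pinene, in the presence of one equivalent of MeOH at −78 °C and followed by oxidative work-up, should give amine 9, which is acylated with methyl chloroformate as in the second stage of step 3. This borane antipode adds to the Re face of aryl aldehydes and is expected to do the same with the N–H aldimine released in the flask; should the first run show the opposite sense, the borane from (+)-α-pinene is used instead.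

Further compounds
F1 | step 8 | (2R)-2-[2,6-dimethoxy-4-(methoxymethoxy)phenyl]-1-methylpiperidine | CN1CCCC[C@@H]1c1c(OC)cc(OCOC)cc1OC
F2 | step 8 | 1-{2,4-dimethoxy-6-(methoxymethoxy)-3-[(2R)-1-methylpiperidin-2-yl]phenyl}ethan-1-one | CN1CCCC[C@@H]1c1c(OC)cc(OCOC)c(C(C)=O)c1OC
F3 | step 10 | 5-hydroxy-7-methoxy-6-[(2R)-1-methylpiperidin-2-yl]-2-phenyl-4H-chromen-4-one | CN1CCCC[C@@H]1c1c(OC)cc2oc(-c3ccccc3)cc(=O)c2c1O
F4 | step 2 | (E)-1-(4-benzyloxy-2,6-dimethoxyphenyl)-N-(trimethylsilyl)methanimine | C[Si](C)(C)/N=C/c1c(OC)cc(OCc2ccccc2)cc1OC
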